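**Retrosynthetic overview**
- The target is the bis-saponification product of its dimethyl ester; the oxirane (the only ring of the target) comes from a reagent-controlled Shi epoxidation of the 4Z olefin of a (2E,4Z)-dienoate.
- Key disconnection C8–C9: a nickel-hydride radical hydroalkylation in which the primary C8 radical from a C1–C8 iodide is joined to the terminal alkene of an unprotected C9–C13 diol ester.
- The C1–C8 iodide comes from (S)-3-bromo-2-methylpropan-1-ol (C7), propyne and methyl but-2-ynoate by a one-pot double syn-carbocupration that sets 4Z and 2E.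
- The C9–C13 alkene comes from an anti-selective Fráter–Seebach hydroxymethylation (C13) of methyl (R)-3-hydroxyhex-5-enoate, made by cobalt-catalysed methoxycarbonylation of (R)-allyloxirane from (R)-epichlorohydrin (C12).
- Ring order: a transient oxirane in the right-hand fragment is made and opened early (steps 4 and 5); the oxirane of the target is closed only after fragment union (step 8).

Assumption: the SMILES is read literally as (2E,4S,5R,7S,12R,13R), which places C3 and C6 cis on the oxirane (the epoxide of a 4Z olefin); both enantiomers of 3-bromo-2-methylpropan-1-ol and of epichlorohydrin are taken as commercial.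

**Route**

Step 1
Reactants: 1 (2S)-3-bromo-2-methylpropan-1-ol
Product: 2 [(2S)-3-bromo-2-methylpropoxy](triethyl)silane
Conditions: Et3SiCl, imidazole, CH2Cl2, 0 °C to rt
Reagents that add atoms: triethylsilyl chloride, CC[Si](Cl)(CC)CC
Why: imidazole-promoted silylation (silyl ether formation) masks the only acidic proton so that the bromide can be converted into a Grignard reagent, and C7 is untouched.

Step 2
Reactants: 2 [(2S)-3-bromo-2-methylpropoxy](triethyl)silane; 3 propyne; 4 methyl but-2-ynoate
Product: 10 methyl (2E,4Z,7R)-8-hydroxy-3,5,7-trimethylocta-2,4-dienoate, via Grignard reagent 5 (not isolated), via alkylcopper 6 (not isolated), via alkenylcopper 7 (not isolated), via cuprio dienoate 8 (not isolated), via silyl dienoate 9 (not isolated)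
Conditions: Mg, Et2O, reflux; CuBr·SMe2, Et2O–Me2S, −45 °C; propyne, −25 °C, then purge; methyl but-2-ynoate, −78 to −50 °C; MeOH, −78 °C; 1 M aq. HCl, THF, 0 °C to rt
Reagents that add atoms: none
Why: Normant carbocupration, in which the alkylcopper adds syn across propyne with the alkyl group on the internal carbon so that C6 and copper are cis (this fixes 4Z), the alkenylcopper then adds syn across the ynoate (conjugate carbocupration) and cold protonation with retention fixes 2E, and dilute acid finally cleaves the triethylsilyl ether while C7 remains a spectator.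

Step 3
Reactants: 10 methyl (2E,4Z,7R)-8-hydroxy-3,5,7-trimethylocta-2,4-dienoate
Product: 11 methyl (2E,4Z,7R)-8-iodo-3,5,7-trimethylocta-2,4-dienoate
Conditions: PPh3, imidazole, I2 (premixed), CH2Cl2, 0 °C, dark
Reagents that add atoms: iodine, II
Why: Appel-type (Garegg–Samuelsson) iodination by SN2 displacement of the alkoxyphosphonium ion at the primary carbon gives the radical precursor without touching the dienoate or C7.

Step 4
Reactants: 12 (2R)-2-(chloromethyl)oxirane; 13 vinylmagnesium bromide
Product: 15 (2R)-2-(prop-2-en-1-yl)oxirane, via chlorohydrin alkoxide 14 (not isolated)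
Conditions: CuI (5 mol%), THF, −78 to −20 °C; then 3 M aq. NaOH, rt; used as a dried ethereal solution
Reagents that add atoms: none
Why: copper-catalysed Grignard opening of the epoxide at its unsubstituted carbon followed by intramolecular Williamson closure onto the chloromethyl carbon breaks no bond at the stereocentre, so the (R)-epichlorohydrin centre becomes C12 of the (R)-oxirane.

Step 5
Reactants: 15 (2R)-2-(prop-2-en-1-yl)oxirane
Product: 16 methyl (3R)-3-hydroxyhex-5-enoate
Conditions: Co2(CO)8 (5 mol%), 3-hydroxypyridine (10 mol%), CO (40 bar), MeOH–THF, 60 °C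
Reagents that add atoms: carbon monoxide, [C-]#[O+]; methanol, CO
Why: cobalt-catalysed carbonylative ring opening (methoxycarbonylation) of a terminal epoxide, in which the cobaltate attacks the CH2 terminus, CO inserts and methanolysis releases the β-hydroxy ester, so the C12–O bond and its configuration are retained.

Step 6
Reactants: 16 methyl (3R)-3-hydroxyhex-5-enoate
Product: 18 methyl (2R,3R)-3-hydroxy-2-(hydroxymethyl)hex-5-enoate, via dilithium dianion 17 (not isolated)
Conditions: LiN(i-Pr)2 (2.2 equiv), THF, −78 to −20 °C; CH2O (gas), −78 °C; aq. NH4Cl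
Reagents that add atoms: formaldehyde, C=O
Why: Fráter–Seebach reaction, in which the chelated alkoxide–enolate dianion undergoes aldol addition to formaldehyde on the face anti to the allyl-bearing substituent of the carbinol carbon, which sets C13 as the 2,3-anti (2R,3R) isomer.

Step 7
Reactants: 11 methyl (2E,4Z,7R)-8-iodo-3,5,7-trimethylocta-2,4-dienoate; 18 methyl (2R,3R)-3-hydroxy-2-(hydroxymethyl)hex-5-enoate (1.5 equiv)
Product: 19 dimethyl (2E,4Z,7S,12R,13R)-12-hydroxy-13-(hydroxymethyl)-3,5,7-trimethyltetradeca-2,4-dienedioate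
Conditions: NiBr2·diglyme (10 mol%), 4,4'-di-tert-butyl-2,2'-bipyridine (12 mol%), (EtO)2MeSiH (2.5 equiv), Na2CO3, DMA, 25 °C
Reagents that add atoms: none
Why: nickel-hydride reductive olefin hydroalkylation, in which Ni–H formed from the silane inserts anti-Markovnikov into the terminal alkene of 18, low-valent nickel converts iodide 11 into the free primary C8 radical, and radical capture at nickel with reductive elimination forges C8–C9, while the hindered trisubstituted dienoate does not insert Ni–H, the free hydroxyls are tolerated and no stereocentre sits at a reacting carbon.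

Step 8
Reactants: 19 dimethyl (2E,4Z,7S,12R,13R)-12-hydroxy-13-(hydroxymethyl)-3,5,7-trimethyltetradeca-2,4-dienedioate
Product: 20 dimethyl (2E,4S,5R,7S,12R,13R)-4,5-epoxy-12-hydroxy-13-(hydroxymethyl)-3,5,7-trimethyltetradec-2-enedioate
Conditions: ent-Shi ketone (L-fructose-derived 1,2:4,5-di-O-isopropylidene-β-L-erythro-2,3-hexodiulo-2,6-pyranose, 0.3 equiv), KHSO5 (as 2KHSO5·KHSO4·K2SO4), K2CO3, Bu4NHSO4, MeCN–CH2(OMe)2, aq. Na2B4O7 buffer pH 10.5, −10 to 0 °C
Reagents that add atoms: potassium peroxymonosulfate KHSO5, [K+].[O-]S(=O)(=O)OO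
Why: Shi asymmetric epoxidation, in which the electrophilic chiral dioxirane attacks only the electron-richer C4=C5 bond (C2=C3 is deactivated by the ester) in a concerted, stereospecific way that keeps C3 and C6 cis, and the L-fructose-derived ketone, through the spiro transition state with C3 and the C5 methyl as the trans pair, delivers oxygen to the face that gives (4S,5R).

Step 9
Reactants: 20 dimethyl (2E,4S,5R,7S,12R,13R)-4,5-epoxy-12-hydroxy-13-(hydroxymethyl)-3,5,7-trimethyltetradec-2-enedioate
Product: 21 (2E,4S,5R,7S,12R,13R)-4,5-epoxy-12-hydroxy-13-(hydroxymethyl)-3,5,7-trimethyltetradec-2-enedioic acid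
Conditions: LiOH (6 equiv), THF–MeOH–H2O, 0 °C to rt; then cold 0.5 M aq. HCl to pH 3.5, immediate EtOAc extraction
Reagents that add atoms: lithium hydroxide, [Li+].[OH-]
Why: saponification (acyl-oxygen ester hydrolysis) of both methyl esters proceeds under basic conditions that leave the epoxide intact, the 2E geometry prevents the C1 carboxylate from reaching C4, and cold, brief acidification liberates the diacid without opening the oxirane or touching any stereocentre.

**Compound list**
1 | (2S)-3-bromo-2-methylpropan-1-ol | BrC[C@@H](C)CO | starting material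
2 | [(2S)-3-bromo-2-methylpropoxy](triethyl)silane | BrC[C@@H](C)CO[Si](CC)(CC)CC | intermediate
3 | propyne | CC#C | starting material
4 | methyl but-2-ynoate | CC#CC(=O)OC | starting material
5 | [(2S)-2-methyl-3-(triethylsilyloxy)propyl]magnesium bromide | Br[Mg]C[C@@H](C)CO[Si](CC)(CC)CC | intermediate
6 | [(2S)-2-methyl-3-(triethylsilyloxy)propyl]copper (MgBr2 complex) | [Cu]C[C@@H](C)CO[Si](CC)(CC)CC | intermediate
7 | [(1Z,4R)-2,4-dimethyl-5-(triethylsilyloxy)pent-1-en-1-yl]copper | [Cu]/C=C(/C)\C[C@@H](C)CO[Si](CC)(CC)CC | intermediate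
8 | methyl (2Z,4Z,7R)-2-cuprio-3,5,7-trimethyl-8-(triethylsilyloxy)octa-2,4-dienoate | COC(=O)/C([Cu])=C(\C)/C=C(/C)\C[C@@H](C)CO[Si](CC)(CC)CC | intermediate
9 | methyl (2E,4Z,7R)-3,5,7-trimethyl-8-(triethylsilyloxy)octa-2,4-dienoate | COC(=O)/C=C(\C)/C=C(/C)\C[C@@H](C)CO[Si](CC)(CC)CC | intermediate
10 | methyl (2E,4Z,7R)-8-hydroxy-3,5,7-trimethylocta-2,4-dienoate | COC(=O)/C=C(\C)/C=C(/C)\C[C@@H](C)CO | intermediate
11 | methyl (2E,4Z,7R)-8-iodo-3,5,7-trimethylocta-2,4-dienoate | COC(=O)/C=C(\C)/C=C(/C)\C[C@@H](C)CI | intermediate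
12 | (2R)-2-(chloromethyl)oxirane, (R)-epichlorohydrin | ClC[C@H]1CO1 | starting material
13 | vinylmagnesium bromide | C=C[Mg]Br | starting material
14 | bromomagnesium (2R)-1-chloropent-4-en-2-olate | C=CC[C@@H](O[Mg]Br)CCl | intermediate
15 | (2R)-2-(prop-2-en-1-yl)oxirane | C=CC[C@@H]1CO1 | intermediate
16 | methyl (3R)-3-hydroxyhex-5-enoate | C=CC[C@@H](O)CC(=O)OC | intermediate
17 | dilithium (3R)-1-methoxyhexa-1,5-diene-1,3-bis(olate) | [Li+].[Li+].C=CC[C@@H]([O-])C=C([O-])OC | intermediate
18 | methyl (2R,3R)-3-hydroxy-2-(hydroxymethyl)hex-5-enoate | C=CC[C@@H](O)[C@@H](CO)C(=O)OC | intermediate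
19 | dimethyl (2E,4Z,7S,12R,13R)-12-hydroxy-13-(hydroxymethyl)-3,5,7-trimethyltetradeca-2,4-dienedioate | COC(=O)/C=C(\C)/C=C(/C)\C[C@@H](C)CCCC[C@@H](O)[C@@H](CO)C(=O)OC | intermediate
20 | dimethyl (2E,4S,5R,7S,12R,13R)-4,5-epoxy-12-hydroxy-13-(hydroxymethyl)-3,5,7-trimethyltetradec-2-enedioate | COC(=O)/C=C(\C)[C@@H]1O[C@]1(C)C[C@@H](C)CCCC[C@@H](O)[C@@H](CO)C(=O)OC | intermediate
21 | (2E,4S,5R,7S,12R,13R)-4,5-epoxy-12-hydroxy-13-(hydroxymethyl)-3,5,7-trimethyltetradec-2-enedioic acid | C/C(=C\C(=O)O)[C@@H]1O[C@]1(C)C[C@@H](C)CCCC[C@@H](O)[C@@H](CO)C(=O)O | target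

**Step count**
Total steps: 9. Longest linear sequence: 6 steps (1, 2, 3, 7, 8, 9; the branch 4, 5, 6, 7, 8, 9 is equally long).

**Three steps most likely to fail, with fallbacks**

Step 7 (fragment union). Ni–H insertion into the homoallylic diol ester may be slow, and 11 may simply be reduced. The fallback sets out from 18 and 11 and comes back at 19; it pre-forms the organometallic partner instead of generating it by Ni–H insertion. Compound 18 is protected with 2,2-dimethoxypropane and PPTS as methyl (4R,5R)-2,2-dimethyl-4-(prop-2-en-1-yl)-1,3-dioxane-5-carboxylate F3. Hydroboration with 9-BBN (THF, rt) gives methyl (4R,5R)-4-[3-(9-borabicyclo[3.3.1]nonan-9-yl)propyl]-2,2-dimethyl-1,3-dioxane-5-carboxylate F4. F4 is coupled with 11 under nickel/diamine alkyl–alkyl Suzuki conditions (NiCl2·glyme, trans-N,N'-dimethylcyclohexane-1,2-diamine, KOt-Bu, i-BuOH, dioxane, rt), in which the C8 radical from 11 is again captured at nickel. This gives methyl (4R,5R)-4-[(5S,7Z,9E)-11-methoxy-5,7,9-trimethyl-11-oxoundeca-7,9-dien-1-yl]-2,2-dimethyl-1,3-dioxane-5-carboxylate F5. AcOH–H2O–THF at 40 °C removes the acetonide and returns 19.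

Step 2 (carbocupration cascade). The alkenylcopper may add sluggishly to the β-methyl ynoate, or the adduct may lose its 2E geometry on warming. The fallback sets out from 2 and comes back at 10; it separates the two C–C bond formations. Compound 7 is made as before and quenched with I2 at −40 °C (copper–iodine exchange with retention) to give triethyl{[(2R,4Z)-5-iodo-2,4-dimethylpent-4-en-1-yl]oxy}silane F1. In parallel, 4 is syn-borylated (B2pin2, CuCl, NaOt-Bu, Xantphos, MeOH, THF) to methyl (2Z)-3-(4,4,5,5-tetramethyl-1,3,2-dioxaborolan-2-yl)but-2-enoate F2. Suzuki–Miyaura coupling of F1 with F2 (Pd(PPh3)4, aq. K3PO4, THF, 50 °C, retention at both alkenes) gives 9, and 1 M HCl in MeOH–THF gives 10.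

Step 8 (face selectivity on a Z-configured trisubstituted dienoate). The spiro transition state may be eroded by the bulky cis substituent at C5. The fallback sets out from 19 and comes back at 20; it gives up catalyst control in favour of separation. Dimethyldioxirane in acetone at −20 °C epoxidises the same C4=C5 bond stereospecifically but on both faces. The two cis-epoxides, 20 and dimethyl (2E,4R,5S,7S,12R,13R)-4,5-epoxy-12-hydroxy-13-(hydroxymethyl)-3,5,7-trimethyltetradec-2-enedioate F6, are diastereomers because of C7, C12 and C13. They are separated by preparative HPLC; 20 is carried into step 9 and F6 is discarded.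

Further compounds
F1 | step 2 | triethyl{[(2R,4Z)-5-iodo-2,4-dimethylpent-4-en-1-yl]oxy}silane | I/C=C(/C)\C[C@@H](C)CO[Si](CC)(CC)CC
F2 | step 2 | methyl (2Z)-3-(4,4,5,5-tetramethyl-1,3,2-dioxaborolan-2-yl)but-2-enoate | COC(=O)/C=C(\C)B1OC(C)(C)C(C)(C)O1
F3 | step 7 | methyl (4R,5R)-2,2-dimethyl-4-(prop-2-en-1-yl)-1,3-dioxane-5-carboxylate | C=CC[C@H]1OC(C)(C)OC[C@H]1C(=O)OC
F4 | step 7 | methyl (4R,5R)-4-[3-(9-borabicyclo[3.3.1]nonan-9-yl)propyl]-2,2-dimethyl-1,3-dioxane-5-carboxylate | C(CCB3C4CCCC3CCC4)[C@H]1OC(C)(C)OC[C@H]1C(=O)OC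
F5 | step 7 | methyl (4R,5R)-4-[(5S,7Z,9E)-11-methoxy-5,7,9-trimethyl-11-oxoundeca-7,9-dien-1-yl]-2,2-dimethyl-1,3-dioxane-5-carboxylate | COC(=O)/C=C(\C)/C=C(/C)\C[C@@H](C)CCCC[C@H]1OC(C)(C)OC[C@H]1C(=O)OC
F6 | step 8 | dimethyl (2E,4R,5S,7S,12R,13R)-4,5-epoxy-12-hydroxy-13-(hydroxymethyl)-3,5,7-trimethyltetradec-2-enedioate | COC(=O)/C=C(\C)[C@H]1O[C@@]1(C)C[C@@H](C)CCCC[C@@H](O)[C@@H](CO)C(=O)OC
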